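**Retrosynthetic overview**

- Target (3S,5S,6S)-triol ⇐ hydrogenolysis of two benzyl ethers ⇐ hydroxyl-directed 1,3-syn reduction of a C3 ketone ⇐ hydrolysis of a C3 1,3-dithiane.
- Key disconnections, made in one flask on (S,S)-1,2:3,4-diepoxybutane (which supplies C4–C7): C3–C4 by a 2-lithio-1,3-dithiane on one epoxide CH2, and C7–aryl by a CuI-catalysed aryl Grignard reagent on the other.
- Feature used: the threo (5S,6S) diol at C5/C6, flanked by the methylenes C4 and C7, is a C2-symmetric L-threitol unit; its two ends are homotopic, so either fragment can go on either end without regioisomers.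
- Fragments: the dithiane from dihydroconiferyl alcohol (C1–C3 with guaiacyl ring A), the Grignard reagent from 1-(benzyloxy)-4-bromobenzene (ring B), the diepoxide from L-threitol 1,4-dimethanesulfonate.
- Ring order: no ring of the target is built (rings A and B are bought); only the two oxiranes (step 1) and the 1,3-dithiane mask (step 4) are made, then opened (step 6) or removed (step 7).

Key step: step 6

Remark: the chain is numbered from C1 (CH2 on guaiacyl ring A) to C7 (CH2 on 4-hydroxyphenyl ring B); the SMILES is read as (3S,5S,6S), i.e. 3,5-syn and 5,6-threo, and L-threitol 1,4-dimethanesulfonate is taken as a purchasable material.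

**Route**

Step 1
Reactants: 1 L-threitol 1,4-dimethanesulfonate
Product: 2 (S,S)-1,2:3,4-diepoxybutane
Conditions: KOH (2.2 equiv), H2O/Et2O, rt; distillation
Reagents that add atoms: none
Why: Double intramolecular Williamson etherification (3-exo-tet epoxide closure) in which each secondary alkoxide displaces the neighbouring primary mesylate, so C2 and C3 are never attacked and the (S,S) configuration of L-threitol is carried into 2.

Step 2
Reactants: 3 dihydroconiferyl alcohol
Product: 4 3-[4-(benzyloxy)-3-methoxyphenyl]propan-1-ol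
Conditions: BnBr, K2CO3, acetone, reflux
Reagents that add atoms: benzyl bromide, BrCc1ccccc1
Why: Williamson ether synthesis in which K2CO3 deprotonates only the phenol, which is far more acidic than the primary alcohol, so benzylation should occur on the phenolic oxygen alone.

Step 3
Reactants: 4 3-[4-(benzyloxy)-3-methoxyphenyl]propan-1-ol
Product: 5 3-[4-(benzyloxy)-3-methoxyphenyl]propanal
Conditions: PhI(OAc)2 (1.1 equiv), 2,2,6,6-tetramethylpiperidin-1-oxyl (10 mol%), CH2Cl2, rt
Reagents that add atoms: none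
Why: Oxoammonium-mediated alcohol oxidation with PhI(OAc)2 as terminal oxidant should stop at the aldehyde under anhydrous conditions and leave the electron-rich aryl benzyl ether untouched.

Step 4
Reactants: 5 3-[4-(benzyloxy)-3-methoxyphenyl]propanal; 6 propane-1,3-dithiol
Product: 7 2-{2-[4-(benzyloxy)-3-methoxyphenyl]ethyl}-1,3-dithiane
Conditions: BF3·OEt2 (cat.), CH2Cl2, 0 °C to rt
Reagents that add atoms: none
Why: Lewis-acid-catalysed dithioacetalisation of an unhindered aliphatic aldehyde is fast at 0 °C, releases only water, and with merely catalytic BF3·OEt2 should not cleave the aryl benzyl ether.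

Step 5
Reactants: 8 1-(benzyloxy)-4-bromobenzene
Product: 9 4-(benzyloxy)phenylmagnesium bromide
Conditions: Mg turnings, I2 (crystal), THF, reflux then rt; titrated solution
Reagents that add atoms: magnesium, [Mg]
Why: Grignard reagent formation by insertion of magnesium into the aryl C–Br bond, to which the benzyl aryl ether is inert.

Step 6
Reactants: 7 2-{2-[4-(benzyloxy)-3-methoxyphenyl]ethyl}-1,3-dithiane; 2 (S,S)-1,2:3,4-diepoxybutane; 9 4-(benzyloxy)phenylmagnesium bromide
Product: 12 (2S,3S)-1-[2-{2-[4-(benzyloxy)-3-methoxyphenyl]ethyl}-1,3-dithian-2-yl]-4-[4-(benzyloxy)phenyl]butane-2,3-diol, via 2-lithiodithiane 10 (not isolated), via lithium epoxy alkoxide 11 (not isolated)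
Conditions: n-BuLi (1.0 equiv), THF, −30 °C; cannula into 2 (1.5 equiv), THF, −78 to −20 °C; then CuI (20 mol%), 9 (3.5 equiv), −30 to 0 °C; aq. NH4Cl
Reagents that add atoms: none
Why: n-BuLi deprotonates C2 of 7 (Corey–Seebach umpolung) and the sulfur-stabilised carbanion 10 attacks a terminal CH2 of 2 in an SN2 epoxide opening, forming C3–C4 and the lithium alkoxide 11, after which CuI catalyses transfer of the aryl group of 9 to the CH2 of the remaining epoxide, forming C7–aryl. The closest known reaction types are the coupling of 2-lithio-1,3-dithianes with terminal epoxides and the CuI-catalysed opening of both ends of 1,2:3,4-diepoxybutane by Grignard reagents, here applied one to each end in sequence. No ring is closed and no stereocentre is created: C5 and C6 are never the site of attack, so they keep the L-threitol configuration and appear as the (5S,6S) threo diol. Mono-opening in the first stage is needed and should follow from inverse addition of 10 to an excess of 2 at −78 °C, the two epoxides of 2 being homotopic (one product whichever end reacts) and the alkoxide of 11 making its neighbouring epoxide less electrophilic towards a second carbanion. Terminal regioselectivity is needed in both stages and comes from the steric bias of monosubstituted oxiranes. The alkoxide of 11 is a spectator in the copper stage, and surplus 2 is arylated at both ends by the excess of 9 to a symmetric diol that is separated by chromatography.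

Step 7
Reactants: 12 (2S,3S)-1-[2-{2-[4-(benzyloxy)-3-methoxyphenyl]ethyl}-1,3-dithian-2-yl]-4-[4-(benzyloxy)phenyl]butane-2,3-diol
Product: 13 (5S,6S)-1-[4-(benzyloxy)-3-methoxyphenyl]-7-[4-(benzyloxy)phenyl]-5,6-dihydroxyheptan-3-one
Conditions: MeI (excess), CaCO3, MeCN/H2O (9:1), 45 °C
Reagents that add atoms: water, O
Why: Alkylative dithioacetal hydrolysis in which S-methylation gives a sulfonium ion that ionises to a thionium ion and is hydrolysed by water, while CaCO3 scavenges HI so that the β,γ-dihydroxy ketone should neither dehydrate nor cyclise and C5/C6 stay untouched.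

Step 8
Reactants: 13 (5S,6S)-1-[4-(benzyloxy)-3-methoxyphenyl]-7-[4-(benzyloxy)phenyl]-5,6-dihydroxyheptan-3-one
Product: 15 (3S,5S,6S)-1-[4-(benzyloxy)-3-methoxyphenyl]-7-[4-(benzyloxy)phenyl]heptane-3,5,6-triol, via diethylboron chelate 14 (not isolated)
Conditions: Et2BOMe (2.2 equiv), THF/MeOH (4:1), −78 °C; NaBH4, −78 °C; AcOH; MeOH co-evaporation
Reagents that add atoms: none
Why: Narasaka–Prasad reduction in which the boron of the C5 diethylborinate is chelated by the C3 carbonyl in a six-membered half-chair (14) with the C5 side chain pseudo-equatorial, and axial attack of hydride on this activated carbonyl sets C3 syn to C5, i.e. (3S), the C6 hydroxyl being unable to form a comparable chelate with the carbonyl.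

Step 9
Reactants: 15 (3S,5S,6S)-1-[4-(benzyloxy)-3-methoxyphenyl]-7-[4-(benzyloxy)phenyl]heptane-3,5,6-triol
Product: 16 (3S,5S,6S)-1-(4-hydroxy-3-methoxyphenyl)-7-(4-hydroxyphenyl)heptane-3,5,6-triol
Conditions: H2 (1 atm), 10% Pd/C, EtOAc/EtOH, rt
Reagents that add atoms: none
Why: Heterogeneous catalytic hydrogenolysis cleaves both benzyl aryl ethers, and since the chain has no benzylic C–O bond (C6 is homobenzylic) the three carbinol stereocentres should be untouched.

**Compound list**

1 | L-threitol 1,4-dimethanesulfonate [(2S,3S)-2,3-dihydroxybutane-1,4-diyl dimethanesulfonate] | CS(=O)(=O)OC[C@H](O)[C@@H](O)COS(C)(=O)=O | starting material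
2 | (S,S)-1,2:3,4-diepoxybutane [(2S,2'S)-2,2'-bioxirane] | C1[C@H](O1)[C@@H](O2)C2 | intermediate
3 | dihydroconiferyl alcohol [4-(3-hydroxypropyl)-2-methoxyphenol] | COc1cc(CCCO)ccc1O | starting material
4 | 3-[4-(benzyloxy)-3-methoxyphenyl]propan-1-ol | COc1cc(CCCO)ccc1OCc1ccccc1 | intermediate
5 | 3-[4-(benzyloxy)-3-methoxyphenyl]propanal | COc1cc(CCC=O)ccc1OCc1ccccc1 | intermediate
6 | propane-1,3-dithiol | SCCCS | starting material
7 | 2-{2-[4-(benzyloxy)-3-methoxyphenyl]ethyl}-1,3-dithiane | COc1cc(CCC2SCCCS2)ccc1OCc1ccccc1 | intermediate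
8 | 1-(benzyloxy)-4-bromobenzene | Brc1ccc(OCc2ccccc2)cc1 | starting material
9 | 4-(benzyloxy)phenylmagnesium bromide | Br[Mg]c1ccc(OCc2ccccc2)cc1 | intermediate
10 | 2-lithio-2-{2-[4-(benzyloxy)-3-methoxyphenyl]ethyl}-1,3-dithiane | COc1cc(CCC2([Li])SCCCS2)ccc1OCc1ccccc1 | intermediate
11 | lithium (1S)-2-[2-{2-[4-(benzyloxy)-3-methoxyphenyl]ethyl}-1,3-dithian-2-yl]-1-[(2S)-oxiran-2-yl]ethan-1-olate | COc1cc(CCC2(C[C@H](O[Li])[C@@H]3CO3)SCCCS2)ccc1OCc1ccccc1 | intermediate
12 | (2S,3S)-1-[2-{2-[4-(benzyloxy)-3-methoxyphenyl]ethyl}-1,3-dithian-2-yl]-4-[4-(benzyloxy)phenyl]butane-2,3-diol | COc1cc(CCC2(C[C@H](O)[C@@H](O)Cc3ccc(OCc4ccccc4)cc3)SCCCS2)ccc1OCc1ccccc1 | intermediate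
13 | (5S,6S)-1-[4-(benzyloxy)-3-methoxyphenyl]-7-[4-(benzyloxy)phenyl]-5,6-dihydroxyheptan-3-one | COc1cc(CCC(=O)C[C@H](O)[C@@H](O)Cc2ccc(OCc3ccccc3)cc2)ccc1OCc1ccccc1 | intermediate
14 | (5S,6S)-1-[4-(benzyloxy)-3-methoxyphenyl]-7-[4-(benzyloxy)phenyl]-5-[(diethylboranyl)oxy]-6-hydroxyheptan-3-one, boron coordinated by the C3 carbonyl oxygen | COc1cc(CCC(=O)C[C@H](OB(CC)CC)[C@@H](O)Cc2ccc(OCc3ccccc3)cc2)ccc1OCc1ccccc1 | intermediate
15 | (3S,5S,6S)-1-[4-(benzyloxy)-3-methoxyphenyl]-7-[4-(benzyloxy)phenyl]heptane-3,5,6-triol | COc1cc(CC[C@H](O)C[C@H](O)[C@@H](O)Cc2ccc(OCc3ccccc3)cc2)ccc1OCc1ccccc1 | intermediate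
16 | (3S,5S,6S)-1-(4-hydroxy-3-methoxyphenyl)-7-(4-hydroxyphenyl)heptane-3,5,6-triol | COc1cc(CC[C@H](O)C[C@H](O)[C@@H](O)Cc2ccc(O)cc2)ccc1O | target

**Step count**

Total: 9 steps. Longest linear sequence: 7 steps (steps 2, 3, 4, 6, 7, 8, 9, from dihydroconiferyl alcohol 3).

**Steps most likely to fail, with fallbacks**

1. Step 6. The first stage may over-react, with a second carbanion 10 opening the remaining epoxide of 11. In the second stage, bromide from the Grignard solution may open the epoxide of 11 faster than the aryl group is transferred.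
   - The fallback splits the union into isolated operations with the order of the nucleophiles reversed; it sets out from 2 and returns at 12.
   - Slow addition of 9 (1 equiv) to 2 (3 equiv) with CuI (10 mol%) in THF at −40 °C should give the mono-arylated epoxy alcohol (1S)-2-[4-(benzyloxy)phenyl]-1-[(2S)-oxiran-2-yl]ethan-1-ol F1. The surplus volatile 2 is removed under vacuum.
   - Silylation (Et3SiCl, imidazole, CH2Cl2) should give triethyl{(1S)-2-[4-(benzyloxy)phenyl]-1-[(2S)-oxiran-2-yl]ethoxy}silane F2.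
   - Opening of F2 at its CH2 by 10 (from 7 and n-BuLi, THF, −30 to 0 °C) should give (2S,3S)-1-[2-{2-[4-(benzyloxy)-3-methoxyphenyl]ethyl}-1,3-dithian-2-yl]-4-[4-(benzyloxy)phenyl]-3-[(triethylsilyl)oxy]butan-2-ol F3.
   - Bu4NF in THF removes the silyl group and the sequence rejoins the route at 12.

2. Step 8. The 1,3-syn facial selectivity may erode if the free C6 hydroxyl competes with the C3 carbonyl for the boron, so that part of the ketone is reduced outside the chelate.
   - The fallback replaces boron chelation by lithium chelation to a protected diol; it sets out from 12 and returns at 15.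
   - 2,2-Dimethoxypropane with catalytic pyridinium p-toluenesulfonate should convert 12 into the acetonide 2-{2-[4-(benzyloxy)-3-methoxyphenyl]ethyl}-2-{[(4S,5S)-5-[4-(benzyloxy)benzyl]-2,2-dimethyl-1,3-dioxolan-4-yl]methyl}-1,3-dithiane F4.
   - Hydrolysis of the dithiane (MeI, CaCO3, aqueous MeCN) should give 4-[4-(benzyloxy)-3-methoxyphenyl]-1-{(4S,5S)-5-[4-(benzyloxy)benzyl]-2,2-dimethyl-1,3-dioxolan-4-yl}butan-2-one F5.
   - Chelation-controlled reduction of this β-alkoxy ketone (LiAlH4, LiI, Et2O, −78 °C; lithium bridging the carbonyl and the dioxolane oxygen on C5) should give the 1,3-syn alcohol (2S)-4-[4-(benzyloxy)-3-methoxyphenyl]-1-{(4S,5S)-5-[4-(benzyloxy)benzyl]-2,2-dimethyl-1,3-dioxolan-4-yl}butan-2-ol F6.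
   - 80% aqueous AcOH at 40 °C removes the acetonide and the sequence rejoins the route at 15.

3. Step 7. The alkylative hydrolysis of the hindered 2,2-dialkyl dithiane may be slow. Over the long reaction time the freed ketone may close a hemiketal through its C6 hydroxyl and lose water (towards a furan), or eliminate the C5 hydroxyl.
   - The fallback caps both hydroxyls and unmasks the ketone oxidatively; it sets out from 12 and returns at 13.
   - Et3SiOTf and 2,6-lutidine (CH2Cl2, −78 °C) should give 2-{2-[4-(benzyloxy)-3-methoxyphenyl]ethyl}-2-{(2S,3S)-4-[4-(benzyloxy)phenyl]-2,3-bis[(triethylsilyl)oxy]butyl}-1,3-dithiane F7.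
   - Oxidative unmasking with I2 and NaHCO3 in aqueous acetone at 0 °C should give (5S,6S)-1-[4-(benzyloxy)-3-methoxyphenyl]-7-[4-(benzyloxy)phenyl]-5,6-bis[(triethylsilyl)oxy]heptan-3-one F8, which cannot form the hemiketal.
   - Brief treatment with HF·pyridine in THF/pyridine at 0 °C removes both silyl groups and the sequence rejoins the route at 13.

**Further compounds**

F1 | step 6 | (1S)-2-[4-(benzyloxy)phenyl]-1-[(2S)-oxiran-2-yl]ethan-1-ol | C1[C@H](O1)[C@@H](O)Cc1ccc(OCc2ccccc2)cc1
F2 | step 6 | triethyl{(1S)-2-[4-(benzyloxy)phenyl]-1-[(2S)-oxiran-2-yl]ethoxy}silane | C1[C@H](O1)[C@@H](O[Si](CC)(CC)CC)Cc1ccc(OCc2ccccc2)cc1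
F3 | step 6 | (2S,3S)-1-[2-{2-[4-(benzyloxy)-3-methoxyphenyl]ethyl}-1,3-dithian-2-yl]-4-[4-(benzyloxy)phenyl]-3-[(triethylsilyl)oxy]butan-2-ol | COc1cc(CCC2(C[C@H](O)[C@@H](O[Si](CC)(CC)CC)Cc3ccc(OCc4ccccc4)cc3)SCCCS2)ccc1OCc1ccccc1
F4 | step 8 | 2-{2-[4-(benzyloxy)-3-methoxyphenyl]ethyl}-2-{[(4S,5S)-5-[4-(benzyloxy)benzyl]-2,2-dimethyl-1,3-dioxolan-4-yl]methyl}-1,3-dithiane | COc1cc(CCC2(C[C@@H]3OC(C)(C)O[C@H]3Cc3ccc(OCc4ccccc4)cc3)SCCCS2)ccc1OCc1ccccc1
F5 | step 8 | 4-[4-(benzyloxy)-3-methoxyphenyl]-1-{(4S,5S)-5-[4-(benzyloxy)benzyl]-2,2-dimethyl-1,3-dioxolan-4-yl}butan-2-one | COc1cc(CCC(=O)C[C@@H]2OC(C)(C)O[C@H]2Cc2ccc(OCc3ccccc3)cc2)ccc1OCc1ccccc1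
F6 | step 8 | (2S)-4-[4-(benzyloxy)-3-methoxyphenyl]-1-{(4S,5S)-5-[4-(benzyloxy)benzyl]-2,2-dimethyl-1,3-dioxolan-4-yl}butan-2-ol | COc1cc(CC[C@H](O)C[C@@H]2OC(C)(C)O[C@H]2Cc2ccc(OCc3ccccc3)cc2)ccc1OCc1ccccc1
F7 | step 7 | 2-{2-[4-(benzyloxy)-3-methoxyphenyl]ethyl}-2-{(2S,3S)-4-[4-(benzyloxy)phenyl]-2,3-bis[(triethylsilyl)oxy]butyl}-1,3-dithiane | COc1cc(CCC2(C[C@H](O[Si](CC)(CC)CC)[C@@H](O[Si](CC)(CC)CC)Cc3ccc(OCc4ccccc4)cc3)SCCCS2)ccc1OCc1ccccc1
F8 | step 7 | (5S,6S)-1-[4-(benzyloxy)-3-methoxyphenyl]-7-[4-(benzyloxy)phenyl]-5,6-bis[(triethylsilyl)oxy]heptan-3-one | COc1cc(CCC(=O)C[C@H](O[Si](CC)(CC)CC)[C@@H](O[Si](CC)(CC)CC)Cc2ccc(OCc3ccccc3)cc2)ccc1OCc1ccccc1
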